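The flavanone (flavanone numbering) is disconnected through ring C at O1–C8a and C4–C4a. This rests on one feature: the ether oxygen O1 and the ketone carbon C4 are bonded to two adjacent carbons of ring A, C8a and C4a, exactly the ortho pair a benzyne acquires when an oxygen nucleophile adds to one end of its triple bond and the carbanion at the other end is acylated within the same molecule. The key step therefore joins a fluoride-generated 3-bromo-5-(methoxymethoxy)benzyne to an enantiopure β-hydroxy ester, forming both bonds and ring C in one operation without touching C2. Its precursors are an ortho-silylaryl triflate carrying bromine beside the triflate for regiocontrol and methyl (S)-3-hydroxy-3-(4-geranyloxyphenyl)propanoate.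

Key step: step 6

Remark: geranyl stands for (2E)-3,7-dimethylocta-2,6-dien-1-yl, and 4-(methoxymethoxy)phenol 1 is taken as a purchasable compound, chosen because brominating it on both sides of the free hydroxyl fixes the position of the acetal without any selective protection.

Step 1
Reactants: 1 4-(methoxymethoxy)phenol
Product: 2 2,6-dibromo-4-(methoxymethoxy)phenol
Conditions: NBS (2.05 equiv), i-Pr2NH (0.2 equiv), CH2Cl2, 0 °C to rt
Reagents that add atoms: N-bromosuccinimide, O=C1CCC(=O)N1Br
Why: Electrophilic aromatic bromination in which the N-bromoamine formed from NBS and the secondary amine hands bromine to the two positions ortho to the hydrogen-bonded free hydroxyl (the para position carries the acetal oxygen), in a medium free of strong acid so that the methoxymethyl ether should survive.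

Step 2
Reactants: 2 2,6-dibromo-4-(methoxymethoxy)phenol
Product: 6 2-bromo-4-(methoxymethoxy)-6-(trimethylsilyl)phenyl trifluoromethanesulfonate, via aryl silyl ether 3 (not isolated), via aryllithium 4 (not isolated), via lithium phenoxide 5 (not isolated)
Conditions: (Me3Si)2NH, THF, 65 °C, then evaporate; n-BuLi (1.05 equiv), THF, −100 to −78 °C; Tf2O (1.2 equiv), −100 °C to rt
Reagents that add atoms: hexamethyldisilazane, C[Si](C)(C)N[Si](C)(C)C; trifluoromethanesulfonic anhydride, O=S(=O)(OS(=O)(=O)C(F)(F)F)C(F)(F)F
Why: O-Silylation is followed by bromine–lithium exchange at one of the two equivalent C–Br bonds (faster at −100 °C than deprotonation next to the acetal), a retro-Brook 1,3 O-to-C silyl shift in 4 driven by formation of phenoxide 5, and O-sulfonylation with Tf2O, the standard way from ortho-bromophenols to ortho-silylaryl triflates.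

Step 3
Reactants: 7 4-hydroxyacetophenone; 8 geranyl bromide
Product: 9 1-[4-(geranyloxy)phenyl]ethan-1-one
Conditions: K2CO3, acetone, 56 °C
Reagents that add atoms: none
Why: Williamson ether synthesis in which the phenoxide displaces bromide from the primary allylic carbon by SN2 without touching the (E)-configured double bond.

Step 4
Reactants: 9 1-[4-(geranyloxy)phenyl]ethan-1-one
Product: 11 methyl 3-[4-(geranyloxy)phenyl]-3-oxopropanoate, via sodium enolate 10 (not isolated)
Conditions: NaH (2.5 equiv), (MeO)2CO (5 equiv), THF, 65 °C; then AcOH, H2O, 0 °C
Reagents that add atoms: dimethyl carbonate, COC(=O)OC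
Why: Crossed Claisen condensation of the ketone enolate with dimethyl carbonate, pulled to completion by deprotonation of the β-keto ester to enolate 10, which the acidic work-up returns as 11.

Step 5
Reactants: 11 methyl 3-[4-(geranyloxy)phenyl]-3-oxopropanoate
Product: 12 methyl (3S)-3-[4-(geranyloxy)phenyl]-3-hydroxypropanoate
Conditions: RuCl[(S,S)-TsDPEN](p-cymene) (1 mol %), HCO2H/Et3N (5:2), EtOAc, 30 °C
Reagents that add atoms: none
Why: Noyori–Ikariya asymmetric transfer hydrogenation, in which the ruthenium hydride and the ligand N–H pass H− and H+ to the ketone through a six-membered outer-sphere transition state with the aryl ring held against the cymene ligand, which with the (S,S) ligand should set the (S) carbinol centre as for other aryl ketones whose second substituent ranks below aryl, while the isolated alkenes and the ester are not reduced.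

Step 6
Reactants: 6 2-bromo-4-(methoxymethoxy)-6-(trimethylsilyl)phenyl trifluoromethanesulfonate; 12 methyl (3S)-3-[4-(geranyloxy)phenyl]-3-hydroxypropanoate
Product: 15 (2S)-5-bromo-2-[4-(geranyloxy)phenyl]-7-(methoxymethoxy)-2,3-dihydro-4H-chromen-4-one, via aryne 13 (not isolated), via aryl anion 14 (not isolated)
Conditions: 6 (1.5 equiv), CsF (4 equiv), THF, 65 °C
Reagents that add atoms: none
Why: Proposed new method: fluoride attacks the silicon of 6, triflate leaves and aryne 13 forms with its triple bond between the future C8a and C4a; the hydroxyl of 12, activated by hydrogen bonding to fluoride, adds its oxygen to C8a, and the carbanion left on C4a (14) attacks the ester carbonyl and expels methoxide, which collects the proton that fluoride had taken. The closest known reaction types are the CsF-mediated annulation of arynes with methyl salicylates to xanthones, in which an oxygen nucleophile adds and the aryl anion is acylated by a methyl ester, and the addition of carboxylic acids across arynes to ortho-hydroxyaryl ketones; what is new is an aliphatic secondary carbinol as the nucleophile and a saturated two-carbon tether to the ester. Ring C closes in the 6-exo-trig mode, the new ring holding O1, C2, C3, C4, C4a and C8a with the carbonyl oxygen outside it. No stereocenter is created: C2 is the carbinol carbon of 12 and keeps all four of its bonds, and since the priority order O > aryl > CH2 > H is the same in 12 and 15, (S) remains (S). The step needs regioselective addition across the aryne, secured by the C5 bromine, whose σ-withdrawal distorts the triple bond so that the far terminus C8a is the more electrophilic carbon and the negative charge builds up on C4a beside the halogen, whereas the C7 acetal oxygen, meta to C8a and para to C4a, pulls only weakly the other way. It also needs acyl capture of the carbanion to outrun protonation, which is why THF, a solvent without acidic C–H bonds, is used and excess CsF binds HF as CsHF2.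

Step 7
Reactants: 15 (2S)-5-bromo-2-[4-(geranyloxy)phenyl]-7-(methoxymethoxy)-2,3-dihydro-4H-chromen-4-one
Product: 16 (2S)-2-[4-(geranyloxy)phenyl]-7-(methoxymethoxy)-2,3-dihydro-4H-chromen-4-one
Conditions: (Me3Si)3SiH (1.2 equiv), AIBN (0.2 equiv), toluene, 80 °C
Reagents that add atoms: none
Why: Radical-chain hydrodebromination in which the silyl radical abstracts bromine from the electron-poor C5–Br bond and the aryl radical takes hydrogen from Si–H before it can reach the remote alkenes, under neutral conditions that should leave the acetal, the ketone and C2 untouched, the silane being kept near stoichiometric and the reaction stopped at full conversion so that reversible silyl-radical addition to the trisubstituted alkenes has no time to scramble the (E) geometry.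

Step 8
Reactants: 16 (2S)-2-[4-(geranyloxy)phenyl]-7-(methoxymethoxy)-2,3-dihydro-4H-chromen-4-one
Product: 18 (2S)-2-[4-(geranyloxy)phenyl]-7-hydroxy-2,3-dihydro-4H-chromen-4-one, via trimethylsilyl ether 17 (not isolated)
Conditions: Me3SiOTf (2.5 equiv), 2,2'-bipyridyl (3.5 equiv), MeCN, 0 °C to rt; then H2O, NaHCO3 (aq)
Reagents that add atoms: none
Why: Silyl-triflate-mediated cleavage of an aryl methoxymethyl ether, in which the N-silylbipyridinium triflate formed in the flask turns the acetal into aryl silyl ether 17 and a pyridinium-bound methoxymethyl unit, both hydrolysed by water, in a medium buffered by excess bipyridyl that should spare the acid-labile geranyl aryl ether and the benzylic C2–O1 bond.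

Compound list
1 | 4-(methoxymethoxy)phenol | COCOc1ccc(O)cc1 | starting material
2 | 2,6-dibromo-4-(methoxymethoxy)phenol | COCOc1cc(Br)c(O)c(Br)c1 | intermediate
3 | [2,6-dibromo-4-(methoxymethoxy)phenoxy]trimethylsilane | COCOc1cc(Br)c(O[Si](C)(C)C)c(Br)c1 | intermediate (not isolated)
4 | [3-bromo-5-(methoxymethoxy)-2-(trimethylsilyloxy)phenyl]lithium | COCOc1cc(Br)c(O[Si](C)(C)C)c([Li])c1 | intermediate (not isolated)
5 | lithium 2-bromo-4-(methoxymethoxy)-6-(trimethylsilyl)phenoxide | COCOc1cc(Br)c([O-])c([Si](C)(C)C)c1.[Li+] | intermediate (not isolated)
6 | 2-bromo-4-(methoxymethoxy)-6-(trimethylsilyl)phenyl trifluoromethanesulfonate | COCOc1cc(Br)c(OS(=O)(=O)C(F)(F)F)c([Si](C)(C)C)c1 | intermediate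
7 | 4-hydroxyacetophenone | CC(=O)c1ccc(O)cc1 | starting material
8 | geranyl bromide, (2E)-1-bromo-3,7-dimethylocta-2,6-diene | CC(C)=CCC/C(C)=C/CBr | starting material
9 | 1-[4-(geranyloxy)phenyl]ethan-1-one | CC(C)=CCC/C(C)=C/COc1ccc(C(C)=O)cc1 | intermediate
10 | sodium (Z)-enolate of methyl 3-[4-(geranyloxy)phenyl]-3-oxopropanoate | CC(C)=CCC/C(C)=C/COc1ccc(/C([O-])=C/C(=O)OC)cc1.[Na+] | intermediate (not isolated)
11 | methyl 3-[4-(geranyloxy)phenyl]-3-oxopropanoate | CC(C)=CCC/C(C)=C/COc1ccc(C(=O)CC(=O)OC)cc1 | intermediate
12 | methyl (3S)-3-[4-(geranyloxy)phenyl]-3-hydroxypropanoate | CC(C)=CCC/C(C)=C/COc1ccc([C@@H](O)CC(=O)OC)cc1 | intermediate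
13 | 3-bromo-5-(methoxymethoxy)benzyne | COCOC1=CC#CC(Br)=C1 | intermediate (not isolated)
14 | caesium {2-bromo-6-[(1S)-1-(4-geranyloxyphenyl)-3-methoxy-3-oxopropoxy]-4-(methoxymethoxy)phenyl}ide | CC(C)=CCC/C(C)=C/COc1ccc([C@@H](Oc2cc(OCOC)cc(Br)[c-]2)CC(=O)OC)cc1.[Cs+] | intermediate (not isolated)
15 | (2S)-5-bromo-2-[4-(geranyloxy)phenyl]-7-(methoxymethoxy)-2,3-dihydro-4H-chromen-4-one | CC(C)=CCC/C(C)=C/COc1ccc([C@@H]2CC(=O)c3c(Br)cc(OCOC)cc3O2)cc1 | intermediate
16 | (2S)-2-[4-(geranyloxy)phenyl]-7-(methoxymethoxy)-2,3-dihydro-4H-chromen-4-one | CC(C)=CCC/C(C)=C/COc1ccc([C@@H]2CC(=O)c3ccc(OCOC)cc3O2)cc1 | intermediate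
17 | (2S)-2-[4-(geranyloxy)phenyl]-7-(trimethylsilyloxy)-2,3-dihydro-4H-chromen-4-one | CC(C)=CCC/C(C)=C/COc1ccc([C@@H]2CC(=O)c3ccc(O[Si](C)(C)C)cc3O2)cc1 | intermediate (not isolated)
18 | (2S)-2-[4-(geranyloxy)phenyl]-7-hydroxy-2,3-dihydro-4H-chromen-4-one | CC(C)=CCC/C(C)=C/COc1ccc([C@@H]2CC(=O)c3ccc(O)cc3O2)cc1 | target

Total step count: 8.
Longest linear sequence: 6 steps (steps 3, 4, 5, 6, 7 and 8); the aryne precursor branch (steps 1 and 2) joins at step 6.

Steps most likely to fail

Step 6 (proposed new method). Several processes could defeat it:
- the carbanion on C4a may be protonated before it reaches the ester, which would leave a simple O-arylation;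
- the hydroxy ester may fragment by retro-aldol cleavage or lose water under fluoride;
- THF may intercept the aryne;
- the product ring may open to the chalcone under base, eroding the configuration at C2.

The fallback uses known chemistry throughout: the rhodium-catalysed asymmetric conjugate addition of an arylboronic acid to a chromone (Hayashi–Miyaura reaction), which forms the C2–aryl bond instead of ring C. It sets out from geranyl bromide 8 and comes back to the route at 16, so that steps 6 and 7 are bypassed. 4-Bromophenol is alkylated with 8 (K2CO3, acetone, 56 °C) to 1-bromo-4-(geranyloxy)benzene F1. Bromine–lithium exchange (n-BuLi, THF, −78 °C), B(OiPr)3 and aqueous NH4Cl should give [4-(geranyloxy)phenyl]boronic acid F2. Commercial 7-hydroxy-4H-chromen-4-one is protected (MOMCl, i-Pr2NEt, CH2Cl2) as 7-(methoxymethoxy)-4H-chromen-4-one F3. F2 is then added to F3 with [Rh(OH)(cod)]2 (monovalent rhodium) and an electron-poor atropisomeric bisphosphine of the MeO-F12-BIPHEP type in toluene–water at 20–40 °C, to give 16. The ligand antipode is the one that delivers the aryl group to the face giving (2S), and the base-free medium avoids opening of the chromone.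

Step 7. The silyl radical may add reversibly to the trisubstituted alkenes, which would isomerise the (E) double bond or hydrosilylate the chain. Prolonged heating with radicals may also engage the aryl ketone. The fallback replaces the radical chain by single-electron photoreduction and runs from 15 to 16: 10-phenylphenothiazine (5 mol %), n-Bu3N, HCO2H, MeCN, 385–390 nm light, rt. The excited phenothiazine transfers an electron to the C5–Br bond, which is activated by the neighbouring carbonyl; bromide leaves and the aryl radical takes hydrogen from the amine radical cation or formate. No metalloid radical able to add to alkenes is present, and the wavelength lies beyond the absorption of the flavanone. This fallback makes no new compound (F0).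

Step 5. Facial discrimination in the hydride transfer to the electron-rich aryl ketone may be incomplete, and no later step can raise the enantiomeric purity. Slow reduction would also prolong exposure of the allylic aryl ether to the acidic medium. The fallback changes from asymmetric catalysis to resolution and runs from 11 back to 12. NaBH4 in MeOH at −20 °C should give racemic methyl 3-[4-(geranyloxy)phenyl]-3-hydroxypropanoate F4. Burkholderia cepacia lipase with vinyl acetate in t-BuOMe at 30 °C is then expected, by the usual preference of this lipase for the enantiomer in which the aryl group acts as the large substituent, to acetylate the (R)-alcohol to methyl (3R)-3-acetoxy-3-[4-(geranyloxy)phenyl]propanoate F5 and to leave the (S)-alcohol 12. The two are separated by chromatography, at the cost of half the material, and the configuration is confirmed against material from step 5.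

Further compounds
F1 | step 6 | 1-bromo-4-(geranyloxy)benzene | CC(C)=CCC/C(C)=C/COc1ccc(Br)cc1
F2 | step 6 | [4-(geranyloxy)phenyl]boronic acid | CC(C)=CCC/C(C)=C/COc1ccc(B(O)O)cc1
F3 | step 6 | 7-(methoxymethoxy)-4H-chromen-4-one | COCOc1ccc2c(=O)ccoc2c1
F0 | step 7 | none | none
F4 | step 5 | racemic methyl 3-[4-(geranyloxy)phenyl]-3-hydroxypropanoate | CC(C)=CCC/C(C)=C/COc1ccc(C(O)CC(=O)OC)cc1
F5 | step 5 | methyl (3R)-3-acetoxy-3-[4-(geranyloxy)phenyl]propanoate | CC(C)=CCC/C(C)=C/COc1ccc([C@H](OC(C)=O)CC(=O)OC)cc1
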